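(The constants used here were set for the occasion; the result is computed.)

Free catalyst is the hand that takes up reagent, and two free catalyst meeting is how it dies.

    reagent + free catalyst ⇌ catalyst intermediate A (K1 = 4.4 M⁻¹, k1 = 18 M⁻¹ min⁻¹)
    catalyst intermediate A → catalyst intermediate B (k2 = 49 min⁻¹)
    substrate + catalyst intermediate B → catalyst intermediate C (k3 = 30 M⁻¹ min⁻¹)
    catalyst intermediate C → free catalyst + target (k4 = 15 min⁻¹)
    2 free catalyst → spent catalyst (k5 = 19 M⁻¹ min⁻¹)

| flask | substrate | reagent | free catalyst | time | remark |
|---|---|---|---|---|---|
| delta | 0.10 M | 1.10 equiv (fed, over 50 h) | 0.07 mol% | 10 d | all else is in the flask from the start; the feed brings no volume worth counting |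
| eta | 0.10 M | 1.10 equiv (fed, over 5.0 h) | 0.07 mol% | 10 d | all else is in the flask from the start; the feed brings no volume worth counting |
| epsilon | 0.10 M (fed, over 50 h) | 1.10 equiv | 0.07 mol% | 10 d | all else is in the flask from the start; the feed brings no volume worth counting |
| zeta | 0.10 M | 1.10 equiv | 0.07 mol% | 10 d | everything together at the start |

- the best flask by amount of target, in percent of the substrate charged; "all alike" if 1.5 percentage points covers them all (delta / eta / epsilon / zeta / all alike)
- amount of target at the end, in percent of the substrate charged, delta
- amount of target at the end, in percent of the substrate charged, eta
- amount of target at the end, in percent of the substrate charged, epsilon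
- amount of target at the end, in percent of the substrate charged, zeta

I turn the question round: for a slow reagent feed to cost nothing, the catalyst would have to outlast the feed. Counting every catalyst as free, with death its sole loss, its first half-life τ is 6.27 h, and at time t it stands at its charge divided by one plus t/τ. The delta feed is longer, by a factor of 7.98, while the eta feed is just inside.

Reagent uptake is pseudo-first-order in reagent, with a constant that fades as the catalyst does, so I can integrate it in closed form. Reagent left is exp(−G), where the reach G is the forward uptake constant over twice the death constant, 0.474, times the logarithm of one plus t/τ. I count the forward step by itself and take each reagent taken up as one target.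

At 10 d the reach is 1.74, so on this reckoning zeta keeps 17.6% of its reagent and makes 90.7% target. With a steady inflow the equation stays linear and still closes: on the reckoning delta holds 73.4% of its reagent at the end of the feed, then 36.5% at 10 d, which makes 69.9% target. Reckoned the same way, eta comes to 87.4% target. My reckoning stops there: epsilon has its reagent from the start, so G gives it the zeta figure and cannot part the two.

The forecast picks epsilon, with delta 70%, eta 90.5%, epsilon 93.8% and zeta 93.5%, holding that “slow substrate feed parks it safely as intermediate B”.

The simulation gives epsilon as best, with delta 70.9%, eta 91.2%, epsilon 96.7% and zeta 94.1%.

Delta falls short because of the death step: the same delta run without that step gives 100% against 70.9%. Starting from the 76.4% of its reagent that delta holds at the end of the feed, the rest of G takes it to 38.0%, and delta stands at 35.5%. My equation is linear in reagent, and on it the neighbour of delta charged with 0.280 equiv should keep the same 36.5% and make 17.8% target. That neighbour keeps 37.7% and makes 17.5%.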